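**Strategy.** Everything rests on cutting the C3′–C4′ and C5′–C6′ bonds of both outer rings (rings B and B′). Each of these rings holds its two oxygens on the neighbouring carbons C4′/C5′, facing the four-carbon arc C3′–C2′–C1′–C6′ with the benzylic CH2 on C1′: a cis-dioxygenated two-carbon unit joined to a 2-substituted butadiene. A twofold thermal Diels–Alder reaction with vinylene carbonate therefore closes both outer carbocycles and installs all four catechol oxygens in one operation. Its precursor is the hexasubstituted bromotrimethoxybenzene core (ring A) carrying two CH2–C(=CH2)–CH=CH2 arms; aromatisation, bromination at C2′/C3′ and demethylation follow.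

Key step: step 3

Remark: ring A is the central ring; in rings B and B′, C1′ bears the CH2, C2′ and C3′ bear bromine in the target, C4′ and C5′ bear oxygen, and C6′ bears hydrogen.
Remark: the two cis-fused units of the cycloadduct and of the derived tetraol form independently, so both are expected as a mixture of a C2-symmetric racemate and a meso form; the SMILES show the C2-symmetric form, and every stereocentre disappears on aromatisation.
Remark: the starting bromide is assumed to be bought as a catalogue compound.

Step 1
Reactants: 1 2-bromo-1,3,5-trimethoxybenzene; 2 paraformaldehyde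
Product: 3 2-bromo-4,6-bis(chloromethyl)-1,3,5-trimethoxybenzene
Conditions: (CH2O)n (6 equiv), HCl (4 M in 1,4-dioxane), AcOH, 20 → 40 °C
Reagents that add atoms: formaldehyde (from paraformaldehyde 2), C=O; hydrogen chloride, Cl
Why: Blanc chloromethylation (electrophilic aromatic substitution by protonated formaldehyde, then OH-to-Cl exchange) should work because each of the two free ring positions is ortho, ortho and para to methoxy groups, the bromine blocks a third substitution, excess formaldehyde and HCl push both sites to the chloride before diarylmethane formation can compete, and the absence of bromide avoids acid-mediated loss or migration of the ring bromine.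

Step 2
Reactants: 3 2-bromo-4,6-bis(chloromethyl)-1,3,5-trimethoxybenzene; 4 chloroprene (2-chlorobuta-1,3-diene)
Product: 6 2-bromo-1,3,5-trimethoxy-4,6-bis(2-methylidenebut-3-en-1-yl)benzene, via buta-1,3-dien-2-ylmagnesium chloride 5 (not isolated)
Conditions: 4 (3 equiv), Mg, ZnCl2 (cat.), BrCH2CH2Br (cat.), THF, reflux; then slow addition to 3, Li2CuCl4 (5 mol %), THF, −20 → 0 °C; BHT on work-up
Reagents that add atoms: chloroprene 4, C=CC(Cl)=C
Why: Kochi-type copper-catalysed cross-coupling of a benzylic chloride with an alkenyl Grignard reagent should substitute both reactive benzylic C–Cl bonds at the magnesium-bearing carbon (diene, not allene), while the hindered aryl bromide should not exchange with the Grignard reagent at or below 0 °C.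

Step 3
Reactants: 6 2-bromo-1,3,5-trimethoxy-4,6-bis(2-methylidenebut-3-en-1-yl)benzene; 7 vinylene carbonate
Product: 8 5,5′-[(5-bromo-2,4,6-trimethoxy-1,3-phenylene)bis(methylene)]bis(cis-3a,4,7,7a-tetrahydro-1,3-benzodioxol-2-one)
Conditions: 7 (20 equiv), BHT (5 mol %), PhMe, argon, sealed tube, 170 °C
Reagents that add atoms: vinylene carbonate 7, O=C1OC=CO1
Why: Each diene arm reaches its s-cis conformer and adds vinylene carbonate in a concerted, suprafacial thermal [4+2] cycloaddition (Diels–Alder reaction) that forms C3′–C4′ and C5′–C6′ and leaves the C1′=C2′ double bond in place. The closest known reaction type is the thermal Diels–Alder addition of vinylene carbonate to isoprene-like 2-alkylbuta-1,3-dienes at 160–180 °C. Rings B and B′ are each closed by intermolecular [4+2] annulation, two σ-bonds per ring being made at once. The two stereocentres of each ring (C4′ and C5′) come out cis because the dienophile is a (Z)-alkene locked in the five-membered carbonate and adds across one face; nothing relates the two rings to each other, and none of the four centres survives aromatisation. Only chemoselectivity is needed, cycloaddition against diene dimerisation and radical polymerisation, and it is secured by the large excess of the symmetric dienophile (which also removes any regiochemical question), the radical inhibitor, exclusion of oxygen and a fully substituted ring A without a reactive site.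

Step 4
Reactants: 8 5,5′-[(5-bromo-2,4,6-trimethoxy-1,3-phenylene)bis(methylene)]bis(cis-3a,4,7,7a-tetrahydro-1,3-benzodioxol-2-one)
Product: 9 4,4′-[(5-bromo-2,4,6-trimethoxy-1,3-phenylene)bis(methylene)]bis(cis-cyclohex-4-ene-1,2-diol)
Conditions: K2CO3 (0.5 equiv), MeOH, 0 °C → rt
Reagents that add atoms: none
Why: Base-catalysed transesterification (methanolysis) of the two cyclic carbonates should release dimethyl carbonate by breaking only C(=O)–O bonds, so each cis-diol keeps the configuration set in step 3 and the aryl bromide, methyl ethers and alkenes are untouched.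

Step 5
Reactants: 9 4,4′-[(5-bromo-2,4,6-trimethoxy-1,3-phenylene)bis(methylene)]bis(cis-cyclohex-4-ene-1,2-diol)
Product: 11 4,4′-[(5-bromo-2,4,6-trimethoxy-1,3-phenylene)bis(methylene)]bis(benzene-1,2-diol), via bis(cyclohex-4-ene-1,2-dione) 10 (not isolated)
Conditions: (COCl)2 (6 equiv), DMSO (12 equiv), CH2Cl2, −78 °C; Et3N (20 equiv), −78 °C → rt
Reagents that add atoms: none
Why: Swern oxidation of all four secondary alcohols should give two cyclohex-4-ene-1,2-dione units that, with the C1′=C2′ double bond already present, stand at the catechol oxidation level and aromatise by amine-mediated double enolisation, activated DMSO not cleaving the C4′–C5′ bond as glycol-cleaving oxidants would.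

Step 6
Reactants: 11 4,4′-[(5-bromo-2,4,6-trimethoxy-1,3-phenylene)bis(methylene)]bis(benzene-1,2-diol)
Product: 12 5,5′-[(5-bromo-2,4,6-trimethoxy-1,3-phenylene)bis(methylene)]bis(3,4-dibromobenzene-1,2-diol)
Conditions: Br2 (4.1 equiv), AcOH, 15 °C → rt
Reagents that add atoms: bromine, BrBr
Why: Electrophilic aromatic bromination should take C2′ (para to the C5′ hydroxyl) and C3′ (ortho to the C4′ hydroxyl) on each catechol, as known for the dibromination of protocatechualdehyde-type 4-substituted catechols, because a bromine at C6′ would put a second ortho substituent beside the CH2 that already abuts the doubly ortho-methoxylated ring A, and ring A itself has no free position.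

Step 7
Reactants: 12 5,5′-[(5-bromo-2,4,6-trimethoxy-1,3-phenylene)bis(methylene)]bis(3,4-dibromobenzene-1,2-diol)
Product: 13 vidalol B, 2-bromo-4,6-bis(2,3-dibromo-4,5-dihydroxybenzyl)benzene-1,3,5-triol
Conditions: BBr3 (12 equiv), CH2Cl2, −78 °C → rt; then H2O, 0 °C
Reagents that add atoms: none
Why: Lewis acid-mediated aryl methyl ether cleavage with BBr3 (O–B coordination, then bromide attack at methyl) should remove the three methoxy groups of ring A while the catechols are held as boron esters until hydrolysis and the aryl C–Br bonds stay inert.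

**Compound list**

1 | 2-bromo-1,3,5-trimethoxybenzene | COc1cc(OC)c(Br)c(OC)c1 | starting material
2 | paraformaldehyde (formaldehyde source; SMILES of the monomer) | C=O | starting material
3 | 2-bromo-4,6-bis(chloromethyl)-1,3,5-trimethoxybenzene | COc1c(CCl)c(OC)c(Br)c(OC)c1CCl | intermediate
4 | chloroprene (2-chlorobuta-1,3-diene) | C=CC(Cl)=C | starting material
5 | buta-1,3-dien-2-ylmagnesium chloride (not isolated) | C=CC(=C)[Mg]Cl | intermediate
6 | 2-bromo-1,3,5-trimethoxy-4,6-bis(2-methylidenebut-3-en-1-yl)benzene | COc1c(CC(=C)C=C)c(OC)c(Br)c(OC)c1CC(=C)C=C | intermediate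
7 | vinylene carbonate (1,3-dioxol-2-one) | O=C1OC=CO1 | starting material
8 | 5,5′-[(5-bromo-2,4,6-trimethoxy-1,3-phenylene)bis(methylene)]bis(cis-3a,4,7,7a-tetrahydro-1,3-benzodioxol-2-one), cis ring fusions, C2-symmetric racemate drawn, meso form alongside | COc1c(CC2=CC[C@H]3OC(=O)O[C@H]3C2)c(OC)c(Br)c(OC)c1CC1=CC[C@H]2OC(=O)O[C@H]2C1 | intermediate
9 | 4,4′-[(5-bromo-2,4,6-trimethoxy-1,3-phenylene)bis(methylene)]bis(cis-cyclohex-4-ene-1,2-diol), cis-diols, C2-symmetric racemate drawn, meso form alongside | COc1c(CC2=CC[C@@H](O)[C@@H](O)C2)c(OC)c(Br)c(OC)c1CC1=CC[C@@H](O)[C@@H](O)C1 | intermediate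
10 | 4,4′-[(5-bromo-2,4,6-trimethoxy-1,3-phenylene)bis(methylene)]bis(cyclohex-4-ene-1,2-dione) (not isolated) | COc1c(CC2=CCC(=O)C(=O)C2)c(OC)c(Br)c(OC)c1CC1=CCC(=O)C(=O)C1 | intermediate
11 | 4,4′-[(5-bromo-2,4,6-trimethoxy-1,3-phenylene)bis(methylene)]bis(benzene-1,2-diol) | COc1c(Cc2ccc(O)c(O)c2)c(OC)c(Br)c(OC)c1Cc1ccc(O)c(O)c1 | intermediate
12 | 5,5′-[(5-bromo-2,4,6-trimethoxy-1,3-phenylene)bis(methylene)]bis(3,4-dibromobenzene-1,2-diol) (vidalol B trimethyl ether) | COc1c(Cc2cc(O)c(O)c(Br)c2Br)c(OC)c(Br)c(OC)c1Cc1cc(O)c(O)c(Br)c1Br | intermediate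
13 | vidalol B, 2-bromo-4,6-bis(2,3-dibromo-4,5-dihydroxybenzyl)benzene-1,3,5-triol (no stereocentres) | Oc1cc(Cc2c(O)c(Br)c(O)c(Cc3cc(O)c(O)c(Br)c3Br)c2O)c(Br)c(Br)c1O | target

**Totals.** Total step count: 7. Longest linear sequence: 7 steps (1 → 13).

**Steps most likely to fail**

Step 3. The two diene arms may dimerise or polymerise thermally faster than the weakly activated dienophile adds, or the reaction may stall after one arm. The fallback sets out from 6 and uses a stronger acceptor dienophile that also brings the dione oxidation level with it. Zinc dechlorination of 4,4,5,5-tetrachloro-1,3-dioxolan-2-one gives 4,5-dichloro-1,3-dioxol-2-one F1. A twofold Diels–Alder reaction of 6 with it (BHT, PhMe, sealed tube, lowest temperature that gives conversion) should give 5,5′-[(5-bromo-2,4,6-trimethoxy-1,3-phenylene)bis(methylene)]bis(cis-3a,7a-dichloro-3a,4,7,7a-tetrahydro-1,3-benzodioxol-2-one) F2. Hydrolysis in aqueous dioxane then strips carbon dioxide and hydrogen chloride to give the tetraketone 10, which enolises to the bis-catechol. The fallback comes back to the route at 11 and makes steps 4 and 5 unnecessary.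

Step 6. Bromination may lose regiocontrol (attack at C6′ in place of C3′), run on to a third bromine per ring, or oxidise the catechols to o-quinones. The fallback sets out from 11 and separates the two brominations, fixing the second by directed metalation. NBS (2 equiv, MeCN, −20 °C) should brominate only para to the C5′ hydroxyl, at C2′, to give 5,5′-[(5-bromo-2,4,6-trimethoxy-1,3-phenylene)bis(methylene)]bis(4-bromobenzene-1,2-diol) F3. Exhaustive O-methylation (MeI, K2CO3, DMF) gives 2-bromo-4,6-bis(2-bromo-4,5-dimethoxybenzyl)-1,3,5-trimethoxybenzene F4. Lithium 2,2,6,6-tetramethylpiperidide (THF, −78 °C) should remove the C3′ proton, the only ring C–H flanked by both a bromine and a methoxy group (directed ortho-lithiation), and trapping with BrCCl2CCl2Br gives 2-bromo-4,6-bis(2,3-dibromo-4,5-dimethoxybenzyl)-1,3,5-trimethoxybenzene F5. BBr3 then cleaves all seven methyl ethers, so the fallback comes back to the route at 13.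

Step 2. The ambident Grignard reagent may couple through its allenic terminus, the benzylic chloride may undergo Wurtz-type homocoupling, or magnesium–bromine exchange may occur at ring A. The fallback sets out from 3 and from the Grignard solution 5 and replaces the copper-catalysed alkylation by a neutral, anhydrous palladium-catalysed coupling. Quenching 5 with Bu3SnCl gives tributyl(buta-1,3-dien-2-yl)stannane F6. Stille coupling of F6 with 3 (Pd(PPh3)4, THF, 60 °C) should engage the benzylic C–Cl bonds much faster than the doubly ortho-substituted, electron-rich aryl bromide. The fallback comes back to the route at 6.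

**Further compounds**

F1 | step 3 | 4,5-dichloro-1,3-dioxol-2-one | O=C1OC(Cl)=C(Cl)O1
F2 | step 3 | 5,5′-[(5-bromo-2,4,6-trimethoxy-1,3-phenylene)bis(methylene)]bis(cis-3a,7a-dichloro-3a,4,7,7a-tetrahydro-1,3-benzodioxol-2-one) | COc1c(CC2=CC[C@@]3(Cl)OC(=O)O[C@@]3(Cl)C2)c(OC)c(Br)c(OC)c1CC1=CC[C@@]2(Cl)OC(=O)O[C@@]2(Cl)C1
F3 | step 6 | 5,5′-[(5-bromo-2,4,6-trimethoxy-1,3-phenylene)bis(methylene)]bis(4-bromobenzene-1,2-diol) | COc1c(Cc2cc(O)c(O)cc2Br)c(OC)c(Br)c(OC)c1Cc1cc(O)c(O)cc1Br
F4 | step 6 | 2-bromo-4,6-bis(2-bromo-4,5-dimethoxybenzyl)-1,3,5-trimethoxybenzene | COc1c(Cc2cc(OC)c(OC)cc2Br)c(OC)c(Br)c(OC)c1Cc1cc(OC)c(OC)cc1Br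
F5 | step 6 | 2-bromo-4,6-bis(2,3-dibromo-4,5-dimethoxybenzyl)-1,3,5-trimethoxybenzene | COc1c(Cc2cc(OC)c(OC)c(Br)c2Br)c(OC)c(Br)c(OC)c1Cc1cc(OC)c(OC)c(Br)c1Br
F6 | step 2 | tributyl(buta-1,3-dien-2-yl)stannane | CCCC[Sn](CCCC)(CCCC)C(=C)C=C
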